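**Retrosynthetic overview**
- Target ⇐ protected flavonol, by one Lewis-acid operation that removes two benzyl ethers and the peri 5-O-methyl group.
- Protected flavonol ⇐ 2'-hydroxychalcone, by a one-pot nitrosative oxidative cyclisation: O1–C2 closes the pyranone, and C3 is functionalised through a C–N bond that is exchanged for C–O.
- Chalcone ⇐ Claisen–Schmidt condensation of a 2'-hydroxy-trimethoxyacetophenone with a 2,4-bis(benzyloxy)-5-methoxybenzaldehyde.
- Aldehyde ⇐ 2,4,5-trimethoxybenzaldehyde, by ortho/para-selective bis-demethylation and benzylation.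
- Ring order: rings A and B are bought as arenes; only the pyranone ring C is built (step 4).

Assumption: the target has no stereocentre and no stereogenic double bond (it is achiral), so no stereocontrol is needed; both aromatic starting materials are taken as catalogue compounds.

**Step 1**
Reactants: 1 2,4,5-trimethoxybenzaldehyde
Product: 2 2,4-dihydroxy-5-methoxybenzaldehyde
Conditions: AlCl3 (5 equiv), CH2Cl2, 0 °C → reflux, 16 h; ice/H2O
Reagents that add atoms: none
Why: Lewis-acid aryl methyl ether cleavage in which the Al-complexed formyl group activates only the ortho (chelated) and para (vinylogous) methoxy groups, so the meta 5-OMe survives; this selective demethylation is recalled as precedented for this aldehyde.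

**Step 2**
Reactants: 2 2,4-dihydroxy-5-methoxybenzaldehyde
Product: 3 2,4-bis(benzyloxy)-5-methoxybenzaldehyde
Conditions: BnBr (2.5 equiv), K2CO3 (3 equiv), DMF, 60 °C
Reagents that add atoms: benzyl bromide, BrCc1ccccc1
Why: Williamson ether synthesis (SN2) on both phenoxides, the hydrogen-bonded 2-OH included at 60 °C, giving ethers that are stable to the base of step 3 and the acid of step 4.

**Step 3**
Reactants: 3 2,4-bis(benzyloxy)-5-methoxybenzaldehyde; 4 1-(2-hydroxy-3,4,6-trimethoxyphenyl)ethan-1-one (2'-hydroxy-3',4',6'-trimethoxyacetophenone)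
Product: 5 (E)-3-[2,4-bis(benzyloxy)-5-methoxyphenyl]-1-(2-hydroxy-3,4,6-trimethoxyphenyl)prop-2-en-1-one
Conditions: KOH (50% aq, 10 equiv), EtOH, rt, 48 h; then dil. HCl
Reagents that add atoms: none
Why: Claisen–Schmidt (crossed aldol) condensation in which only the ketone can enolise and E1cB dehydration gives the conjugated E-enone under thermodynamic control; benzyl and methyl ethers are base-stable.

**Step 4**
Reactants: 5 (E)-3-[2,4-bis(benzyloxy)-5-methoxyphenyl]-1-(2-hydroxy-3,4,6-trimethoxyphenyl)prop-2-en-1-one
Product: 9 2-[2,4-bis(benzyloxy)-5-methoxyphenyl]-3-hydroxy-5,7,8-trimethoxy-4H-chromen-4-one, via flavanone 6 (not isolated), via 3-oximinoflavanone 7 (not isolated), via chromane-3,4-dione 8 (not isolated)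
Conditions: conc. HCl (cat.), EtOH–1,4-dioxane, 70 °C, 12 h; then isopentyl nitrite (3 equiv, slow addition), 45 °C, closed flask, 6 h; then H2O, 45 °C, 1 h (one pot)
Reagents that add atoms: isopentyl nitrite, CC(C)CCON=O (N and O of intermediate 7; net source of the C3 oxygen of 8 and 9, relayed through water)
Why: Proposed new method: a one-pot nitrosative oxidative cyclisation of a 2'-hydroxychalcone to a flavonol — acid-catalysed 6-endo-trig oxa-Michael addition closes the pyranone (O1–C2) to flavanone 6 (helped by the 6'-OMe twist; no epoxide, hence no aurone channel), the enol of 6 is C-nitrosated at C3 by NO+ from nitrite/HCl (C–N bond) and tautomerises to α-keto-oxime 7, which drains the chalcone⇌flavanone equilibrium, a second equivalent of nitrite then nitrosates the oxime nitrogen, water adds at C3 and N2O leaves (nitrosative de-oximation) to give dione 8, and enolisation of 8 to the 3-hydroxy-4-pyranone 9 erases the transient racemic C2 centre; the closest known chemistry is the Kostanecki flavonol synthesis (isolated flavanone → 3-isonitrosoflavanone → separate hot-acid hydrolysis) together with the nitrosative cleavage of α-isonitroso ketones to 1,2-diketones, which as far as I know have not been merged into a single chalcone-to-flavonol operation.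

**Step 5**
Reactants: 9 2-[2,4-bis(benzyloxy)-5-methoxyphenyl]-3-hydroxy-5,7,8-trimethoxy-4H-chromen-4-one
Product: 10 2-(2,4-dihydroxy-5-methoxyphenyl)-3,5-dihydroxy-7,8-dimethoxy-4H-chromen-4-one (3,5,2',4'-tetrahydroxy-7,8,5'-trimethoxyflavone)
Conditions: BCl3 (1 M in CH2Cl2, 8 equiv), pentamethylbenzene (6 equiv), CH2Cl2, −78 °C (1 h) → 0 °C (3 h); then H2O
Reagents that add atoms: none
Why: Lewis-acid ether cleavage in which the benzyl aryl ethers fall at −78 °C with the benzyl cation trapped by pentamethylbenzene, and on warming only the 5-OMe, held in a six-membered boron chelate with C4=O, is demethylated, while the non-chelated 7-, 8- and 5'-OMe groups remain; no stereocentre is involved.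

**Compound list**
1 | 2,4,5-trimethoxybenzaldehyde | COc1cc(OC)c(C=O)cc1OC | starting material
2 | 2,4-dihydroxy-5-methoxybenzaldehyde | COc1cc(C=O)c(O)cc1O | intermediate
3 | 2,4-bis(benzyloxy)-5-methoxybenzaldehyde | COc1cc(C=O)c(OCc2ccccc2)cc1OCc1ccccc1 | intermediate
4 | 1-(2-hydroxy-3,4,6-trimethoxyphenyl)ethan-1-one | CC(=O)c1c(O)c(OC)c(OC)cc1OC | starting material
5 | (E)-3-[2,4-bis(benzyloxy)-5-methoxyphenyl]-1-(2-hydroxy-3,4,6-trimethoxyphenyl)prop-2-en-1-one | COc1cc(/C=C/C(=O)c2c(O)c(OC)c(OC)cc2OC)c(OCc2ccccc2)cc1OCc1ccccc1 | intermediate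
6 | rac-2-[2,4-bis(benzyloxy)-5-methoxyphenyl]-5,7,8-trimethoxychroman-4-one (flavanone, racemic at C2, not isolated) | COc1cc(C2CC(=O)c3c(OC)cc(OC)c(OC)c3O2)c(OCc2ccccc2)cc1OCc1ccccc1 | intermediate
7 | rac-2-[2,4-bis(benzyloxy)-5-methoxyphenyl]-3-(hydroxyimino)-5,7,8-trimethoxychroman-4-one (racemic at C2, oxime geometry undefined, not isolated) | COc1cc(C2Oc3c(OC)c(OC)cc(OC)c3C(=O)C2=NO)c(OCc2ccccc2)cc1OCc1ccccc1 | intermediate
8 | rac-2-[2,4-bis(benzyloxy)-5-methoxyphenyl]-5,7,8-trimethoxychromane-3,4-dione (racemic at C2, keto tautomer of 9, not isolated) | COc1cc(C2Oc3c(OC)c(OC)cc(OC)c3C(=O)C2=O)c(OCc2ccccc2)cc1OCc1ccccc1 | intermediate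
9 | 2-[2,4-bis(benzyloxy)-5-methoxyphenyl]-3-hydroxy-5,7,8-trimethoxy-4H-chromen-4-one | COc1cc(-c2oc3c(OC)c(OC)cc(OC)c3c(=O)c2O)c(OCc2ccccc2)cc1OCc1ccccc1 | intermediate
10 | 2-(2,4-dihydroxy-5-methoxyphenyl)-3,5-dihydroxy-7,8-dimethoxy-4H-chromen-4-one (achiral) | COc1cc(-c2oc3c(OC)c(OC)cc(O)c3c(=O)c2O)c(O)cc1O | target

**Totals**
Total step count: 5. Longest linear sequence: 5 (1 → 2 → 3 → 5 → 9 → 10); ketone 4 enters at step 3.

**Three steps most likely to fail**

Step 4 (the proposed new step). The risks are C-nitrosation of the free-phenol ring of residual chalcone (para to OH), nitrosation of the electron-rich ether rings, incomplete de-oximation, and some acid loss of benzyl groups. The fallback uses known chemistry and sets out from chalcone 5. Catalytic I2 in DMSO at 130 °C effects oxidative 6-endo cyclisation and dehydrogenation (no aurone) to the flavone 2-[2,4-bis(benzyloxy)-5-methoxyphenyl]-5,7,8-trimethoxy-4H-chromen-4-one F1. Dimethyldioxirane in acetone at 0 °C then epoxidises C2=C3 to rac-2-[2,4-bis(benzyloxy)-5-methoxyphenyl]-2,3-epoxy-5,7,8-trimethoxychroman-4-one F2, which is not isolated. A trace of p-TsOH opens F2 at C2 and proton loss from C3 gives the flavonol; the fallback comes back to the route at compound 9.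

Step 5. BCl3 may be slow on the 5-OMe because the 3-OH also chelates boron. On over-exposure it may also cleave the 8-OMe (flanked by two oxygens) or the 5'-OMe next to the freed 4'-O–B. The fallback sets out from compound 9 and separates the two tasks. Hydrogenolysis (H2, Pd/C, EtOAc–MeOH, rt) gives 2-(2,4-dihydroxy-5-methoxyphenyl)-3-hydroxy-5,7,8-trimethoxy-4H-chromen-4-one F3. Anhydrous AlCl3 in MeCN (rt to 50 °C) then removes only the peri 5-methyl group through the aluminium chelate with C4=O; the fallback comes back at compound 10.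

Step 3. The aldehyde is electron-rich and ortho-substituted and the o-hydroxyketone is hindered, so the condensation can stall. Any premature ring closure to flavanone 6 is harmless, since step 4 passes through 6. The fallback sets out from compounds 3 and 4 and replaces the thermodynamic condensation by a directed aldol. The dianion of 4 (LiHMDS, 2.2 equiv, THF, −78 °C) adds to 3 to give rac-3-[2,4-bis(benzyloxy)-5-methoxyphenyl]-3-hydroxy-1-(2-hydroxy-3,4,6-trimethoxyphenyl)propan-1-one F4. Catalytic p-TsOH in CH2Cl2 at rt then dehydrates F4 through the stabilised benzylic cation to the E-enone; the fallback comes back at compound 5.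

**Further compounds**
F1 | step 4 | 2-[2,4-bis(benzyloxy)-5-methoxyphenyl]-5,7,8-trimethoxy-4H-chromen-4-one | COc1cc(-c2cc(=O)c3c(OC)cc(OC)c(OC)c3o2)c(OCc2ccccc2)cc1OCc1ccccc1
F2 | step 4 | rac-2-[2,4-bis(benzyloxy)-5-methoxyphenyl]-2,3-epoxy-5,7,8-trimethoxychroman-4-one | COc1cc(C23OC2C(=O)c2c(OC)cc(OC)c(OC)c2O3)c(OCc2ccccc2)cc1OCc1ccccc1
F3 | step 5 | 2-(2,4-dihydroxy-5-methoxyphenyl)-3-hydroxy-5,7,8-trimethoxy-4H-chromen-4-one | COc1cc(-c2oc3c(OC)c(OC)cc(OC)c3c(=O)c2O)c(O)cc1O
F4 | step 3 | rac-3-[2,4-bis(benzyloxy)-5-methoxyphenyl]-3-hydroxy-1-(2-hydroxy-3,4,6-trimethoxyphenyl)propan-1-one | COc1cc(C(O)CC(=O)c2c(O)c(OC)c(OC)cc2OC)c(OCc2ccccc2)cc1OCc1ccccc1
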